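The plan rests on cutting C3–C6, the bond through which the α-methylbutenolide (C3=C4(Me)–C5(=O)–O–C6) is fused to the 14-membered carbocycle (numbering: acetoxy carbon C1, C2, C3, then C6, C7=C8, C9, C10, epoxide C11–C12, C13, C14, C15=C16). C6 is both the lactone O–CH and allylic to C7=C8, so it can be made from an enal and a C3-metallated enoate. The open-chain precursor carries a (Z)-β-triflyloxy-α-methyl enoate at one end and the C6 enal at the other. A single Ni/Cr operation on it forms C3–C6, closes the carbocycle, sets C6 and lets the cis alkoxide lactonise. The chain comes from nerol and two acetoacetates.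

Key step: step 17

Assumption: the senses of induction of (R)-BINOL–Ti (step 12) and of the (S)-oxazoline–sulfonamide–Cr complex (step 17) are assigned by analogy with simple enals. Each is checked (MTPA esters at C1, NOE correlation at C6), and the equally available mirror-image ligand is used if the sense is reversed.

Step 1
Reactants: 1 nerol
Product: 2 (2S,3R)-2,3-epoxynerol, [(2S,3R)-3-methyl-3-(4-methylpent-3-en-1-yl)oxiran-2-yl]methanol (cis epoxide: CH2OH and the homoprenyl chain on the same face)
Conditions: Ti(OiPr)4 (5 mol %), L-(+)-DET (7 mol %), t-BuOOH (in decane), 4 Å MS, CH2Cl2, −20 °C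
Reagents that add atoms: tert-butyl hydroperoxide, CC(C)(C)OO
Why: The Katsuki–Sharpless asymmetric epoxidation is directed by the allylic hydroxyl, so the remote olefin is untouched, L-(+)-tartrate delivers oxygen to the face that gives 2S,3R, and the Z geometry of nerol is carried stereospecifically into the cis epoxide, fixing C11 (S) and C12 (R).

Step 2
Reactants: 2 (2S,3R)-2,3-epoxynerol
Product: 3 epoxy triflate, [(2S,3R)-3-methyl-3-(4-methylpent-3-en-1-yl)oxiran-2-yl]methyl trifluoromethanesulfonate
Conditions: Tf2O, 2,6-lutidine, CH2Cl2, −78 °C; cold aq. NaHCO3 wash, used at once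
Reagents that add atoms: trifluoromethanesulfonic anhydride, O=S(=O)(OS(=O)(=O)C(F)(F)F)C(F)(F)F
Why: O-Sulfonylation of a primary alcohol with a hindered base touches neither epoxide carbon, and a triflate is preferred to an iodide because it couples at −78 °C and cannot suffer halophilic attack with reductive opening of the epoxide.

Step 3
Reactants: 3 epoxy triflate; 4 methyl acetoacetate
Product: 6 epoxy β-keto ester methyl 5-[(2S,3R)-3-methyl-3-(4-methylpent-3-en-1-yl)oxiran-2-yl]-3-oxopentanoate, via acetoacetate dianion 5 (not isolated)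
Conditions: 4 (1.5 equiv), NaH, THF, 0 °C; n-BuLi, 0 °C; then 3, −78 → −30 °C; sat. aq. NH4Cl
Reagents that add atoms: none
Why: γ-Alkylation of an acetoacetate dianion (SN2) takes place at its more basic terminal carbon and at the unhindered primary C–OTf carbon much faster than at the trisubstituted epoxide, forming C9–C10 without touching C11 or C12.

Step 4
Reactants: 6 epoxy β-keto ester
Product: 8 (Z)-enol phosphate methyl (2Z)-3-(diethoxyphosphoryloxy)-5-[(2S,3R)-3-methyl-3-(4-methylpent-3-en-1-yl)oxiran-2-yl]pent-2-enoate, via chelated sodium enolate 7 (not isolated)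
Conditions: NaH, Et2O, 0 °C; ClP(O)(OEt)2, 0 °C
Reagents that add atoms: diethyl chlorophosphate, CCOP(=O)(Cl)OCC
Why: O-Phosphorylation of the sodium-chelated, U-shaped enolate in ether places the phosphate cis to the ester (Z), and prompt trapping at 0 °C outruns 5-exo opening of the epoxide by the stabilised enolate.

Step 5
Reactants: 8 (Z)-enol phosphate
Product: 9 (E)-enoate, methyl (2E)-3-methyl-5-[(2S,3R)-3-methyl-3-(4-methylpent-3-en-1-yl)oxiran-2-yl]pent-2-enoate
Conditions: Me2CuLi (from MeLi and CuI), Et2O, −78 → −45 °C; aq. NH4Cl/NH3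
Reagents that add atoms: lithium dimethylcuprate, [Li+].C[Cu-]C
Why: Enol phosphate–organocuprate coupling (conjugate addition–elimination) replaces the phosphate by methyl with retention, so the chain ends trans to the ester (C7=C8 E), while the trisubstituted epoxide and the β,β-disubstituted enoate product are inert to the cuprate below −40 °C.

Step 6
Reactants: 9 (E)-enoate
Product: 10 allylic alcohol, (2E)-3-methyl-5-[(2S,3R)-3-methyl-3-(4-methylpent-3-en-1-yl)oxiran-2-yl]pent-2-en-1-ol
Conditions: DIBAL-H (2.2 equiv), CH2Cl2, −78 °C; aq. potassium sodium tartrate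
Reagents that add atoms: none
Why: DIBAL-H 1,2-reduction of an enoate to the allylic alcohol is fast at −78 °C, where the epoxide is not opened, and the tartrate work-up avoids acid.

Step 7
Reactants: 10 allylic alcohol
Product: 11 PMB ether, the C6 4-methoxybenzyl ether of 10
Conditions: PMBCl, NaH, Bu4NI (cat.), DMF, 0 °C → rt
Reagents that add atoms: 4-methoxybenzyl chloride, COc1ccc(CCl)cc1
Why: Williamson etherification under basic conditions is harmless to the epoxide and installs a group that is later removed oxidatively beside a silyl ether, an enol triflate and the epoxide.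

Step 8
Reactants: 11 PMB ether
Product: 12 C1 allylic alcohol, (2E)-5-[(2R,3S)-3-{(3E)-5-[(4-methoxybenzyl)oxy]-3-methylpent-3-en-1-yl}-2-methyloxiran-2-yl]-2-methylpent-2-en-1-ol
Conditions: SeO2 (0.3 equiv), t-BuOOH (3 equiv, in decane), CH2Cl2, 0 °C → rt, no acid additive
Reagents that add atoms: tert-butyl hydroperoxide, CC(C)(C)OO (terminal oxygen source, relayed by catalytic selenium dioxide, O=[Se]=O)
Why: Selenium dioxide allylic oxidation (ene reaction, then [2,3]-sigmatropic shift) prefers the terminal olefin over C7=C8, which is deactivated by its allylic ether oxygen, and oxidises the methyl trans to the chain to give the E product, as is well known for geranyl and neryl ethers.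

Step 9
Reactants: 12 C1 allylic alcohol
Product: 13 C1 enal, (2E)-5-[(2R,3S)-3-{(3E)-5-[(4-methoxybenzyl)oxy]-3-methylpent-3-en-1-yl}-2-methyloxiran-2-yl]-2-methylpent-2-enal
Conditions: MnO2 (excess), CH2Cl2, rt
Reagents that add atoms: none
Why: MnO2 oxidises only allylic alcohols, under neutral conditions and without E/Z isomerisation, and material already over-oxidised in step 8 converges on the same (E)-enal.

Step 10
Reactants: 14 methyl 2-methylacetoacetate
Product: 15 methyl 2-methyl-3-(trimethylsilyloxy)but-2-enoate (olefin geometry irrelevant)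
Conditions: TMSCl, Et3N, toluene, rt
Reagents that add atoms: chlorotrimethylsilane, C[Si](C)(C)Cl
Why: Soft enolisation and O-silylation of a β-keto ester is the standard first stage towards a 1,3-bis(silyloxy)diene.

Step 11
Reactants: 15 methyl 2-methyl-3-(trimethylsilyloxy)but-2-enoate
Product: 17 bis(silyl) dienol ether 1-methoxy-2-methyl-1,3-bis(trimethylsilyloxy)buta-1,3-diene, via lithium dienolate 16 (not isolated)
Conditions: LDA (commercial solution), THF, −78 °C; TMSCl, −78 °C → rt; filtration under argon, used crude
Reagents that add atoms: chlorotrimethylsilane, C[Si](C)(C)Cl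
Why: Kinetic γ-deprotonation of the silyloxy enoate and O-silylation of the extended enolate gives the diene, whose geometry does not matter because C4 becomes sp2 again in step 14.

Step 12
Reactants: 13 C1 enal; 17 bis(silyl) dienol ether
Product: 19 δ-hydroxy β-keto ester (C5 methyl ester; C4H(Me) as epimer mixture; C3 ketone; C2H2; (1R)-carbinol; 15E olefin; 11S,12R cis epoxide; 7E olefin; C6H2OPMB), via bis-silylated aldol adduct 18 (not isolated)
Conditions: Ti(OiPr)4/(R)-BINOL (1:1, 15 mol %), 4 Å MS, THF, −78 °C → rt; then TBAF/AcOH (1:1), THF, 0 °C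
Reagents that add atoms: none
Why: In this catalytic asymmetric vinylogous Mukaiyama aldol reaction the BINOL–titanium Lewis acid activates the enal for attack by the terminal γ-carbon of the diene on its Re face, forming C1–C2 and setting C1 (R) under catalyst control, and acetic-acid-buffered fluoride then removes both TMS groups without any acid able to open the epoxide.

Step 13
Reactants: 19 δ-hydroxy β-keto ester
Product: 20 δ-silyloxy β-keto ester, the C1 tert-butyldimethylsilyl ether of 19
Conditions: TBSCl, imidazole, DMF, 0 °C → rt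
Reagents that add atoms: tert-butyldimethylsilyl chloride, CC(C)(C)[Si](C)(C)Cl
Why: Standard silylation of a secondary allylic alcohol avoids Lewis acidic silyl triflates, and a silyl ether is carried instead of the final acetate because a β-acyloxy ketone would eliminate under the base of step 14.

Step 14
Reactants: 20 δ-silyloxy β-keto ester
Product: 22 (Z)-enol triflate (C3(OTf)=C4(Me)CO2Me having OTf cis to CO2Me; otherwise as 20), via chelated lithium enolate 21 (not isolated)
Conditions: LiHMDS (1.05 equiv), toluene, −78 → 0 °C; Tf2O, −78 °C; pH 7 buffer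
Reagents that add atoms: trifluoromethanesulfonic anhydride, O=S(=O)(OS(=O)(=O)C(F)(F)F)C(F)(F)F
Why: In this chelation-controlled enol triflation one equivalent of base removes only the doubly activated C4–H, lithium in a non-coordinating solvent locks the enolate in the U shape, and O-sulfonylation of the ketone oxygen gives the tetrasubstituted triflate cis to the ester, as known for α-substituted acetoacetates.

Step 15
Reactants: 22 (Z)-enol triflate
Product: 23 C6 allylic alcohol (22 without the PMB group)
Conditions: DDQ (1.2 equiv), CH2Cl2/pH 7 phosphate buffer (10:1), 0 °C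
Reagents that add atoms: none
Why: Oxidative PMB cleavage (hydride abstraction from the electron-rich benzyl ether, then hydrolysis of the oxocarbenium ion) in a buffered two-phase medium leaves the silyl ether, the enol triflate, the epoxide and the trisubstituted olefins alone.

Step 16
Reactants: 23 C6 allylic alcohol
Product: 24 open-chain triflate enal (C6 (E)-enal at one end, (Z)-C3(OTf)=C4(Me)CO2Me at the other; 1R silyl ether, 15E, 11S,12R cis epoxide, 7E)
Conditions: MnO2 (excess), CH2Cl2, rt
Reagents that add atoms: none
Why: Neutral MnO2 oxidation of the only free allylic alcohol gives the enal with its E geometry retained.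

Step 17
Reactants: 24 open-chain triflate enal
Product: 26 macrocyclic butenolide C1 silyl ether (1R,6R,11S,12R; 7E,15E), via ring-closed hydroxy enoate 25 (not isolated)
Conditions: CrCl2 (8 equiv), (S)-N-[2-(4-isopropyl-4,5-dihydrooxazol-2-yl)-6-methylphenyl]methanesulfonamide (8.8 equiv), Et3N (8.5 equiv), THF, rt (complex pre-formed); NiCl2·(2,9-dimethyl-1,10-phenanthroline) (0.3 equiv), LiCl; 24 in THF by syringe pump over 16 h (final ca. 1 mM), rt; aq. potassium serinate/NaHCO3
Reagents that add atoms: none
Why: Proposed new method: Ni(0), formed from NiCl2 by Cr(II), inserts with retention into the C3–OTf bond that the ester makes electron-poor, the alkenyl group passes to Cr(III), the alkenylchromium adds 1,2 to the C6 aldehyde, and the alkoxide of 25 attacks the C5 ester held cis to it and expels methoxide. The closest known reaction types are intermolecular Nozaki–Hiyama–Kishi couplings of (Z)-β-iodo- or β-triflyloxyacrylates with aldehydes, which give butenolides directly, and Nozaki–Hiyama–Kishi macrocyclisations of simple alkenyl halides onto aldehydes in cembranoid work; what is new is a tetrasubstituted β-triflyloxy enoate closing a large ring. The 14-membered carbocycle closes by intramolecular carbonyl addition (14-exo-trig at C6) under pseudo-high dilution, and the butenolide closes by 5-exo-trig acyl substitution. C6 (R) requires attack on the Si face of the enal, which the oxazoline–sulfonamide ligand on chromium is meant to impose and which the C1 silyloxy centre two atoms from C3 may reinforce or oppose, so both ligand antipodes are tried and the C6 epimers are separable. The step needs three selectivities: aldehyde over ester, epoxide and silyl ether, given by the weakly basic organochromium; retention of the Z geometry, typical of Ni/Cr couplings and the guarantee of lactonisation; and cyclisation over oligomerisation, favoured by slow addition and by the three fixed olefins and the cis epoxide, which limit chain freedom. No leaving group sits on C2, so β-elimination of the alkenyl metal is excluded, and pre-forming the Cr–ligand complex leaves no free amine to eliminate triflic acid towards an allenoate.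

Step 18
Reactants: 26 macrocyclic butenolide C1 silyl ether
Product: 27 C1 alcohol (deacetyl target)
Conditions: TBAF/AcOH (1:1), THF, 0 °C → rt
Reagents that add atoms: none
Why: Fluoride desilylation buffered with acetic acid is neither basic enough to deprotonate the butenolide at C6 (epimerisation) nor acidic enough to open the epoxide.

Step 19
Reactants: 27 C1 alcohol
Product: 28 target CNP0302675.1
Conditions: Ac2O, pyridine, DMAP (cat.), CH2Cl2, 0 °C
Reagents that add atoms: acetic anhydride, CC(=O)OC(C)=O
Why: DMAP-catalysed acetylation of the only free hydroxyl proceeds with retention at C1 under conditions too mild to epimerise C6 or eliminate the new allylic acetate.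

Compound list
1 | nerol, (2Z)-3,7-dimethylocta-2,6-dien-1-ol | OC/C=C(/C)CCC=C(C)C | starting material
2 | (2S,3R)-2,3-epoxynerol | OC[C@@H]1O[C@]1(C)CCC=C(C)C | intermediate
3 | (2S,3R)-epoxyneryl triflate | O=S(=O)(OC[C@@H]1O[C@]1(C)CCC=C(C)C)C(F)(F)F | intermediate
4 | methyl acetoacetate | CC(=O)CC(=O)OC | starting material
5 | sodium lithium dianion of methyl acetoacetate (not isolated) | C=C([O-])C=C([O-])OC.[Na+].[Li+] | intermediate
6 | methyl 5-[(2S,3R)-3-methyl-3-(4-methylpent-3-en-1-yl)oxiran-2-yl]-3-oxopentanoate | COC(=O)CC(=O)CC[C@@H]1O[C@]1(C)CCC=C(C)C | intermediate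
7 | chelated (Z)-sodium enolate of 6 (not isolated) | COC(=O)/C=C(\[O-])CC[C@@H]1O[C@]1(C)CCC=C(C)C.[Na+] | intermediate
8 | (Z)-enol diethyl phosphate of 6 | COC(=O)/C=C(OP(=O)(OCC)OCC)/CC[C@@H]1O[C@]1(C)CCC=C(C)C | intermediate
9 | methyl (2E)-3-methyl-5-[(2S,3R)-3-methyl-3-(4-methylpent-3-en-1-yl)oxiran-2-yl]pent-2-enoate | COC(=O)/C=C(\C)CC[C@@H]1O[C@]1(C)CCC=C(C)C | intermediate
10 | (2E)-3-methyl-5-[(2S,3R)-3-methyl-3-(4-methylpent-3-en-1-yl)oxiran-2-yl]pent-2-en-1-ol | OC/C=C(\C)CC[C@@H]1O[C@]1(C)CCC=C(C)C | intermediate
11 | C6 4-methoxybenzyl ether of 10 | COc1ccc(COC/C=C(\C)CC[C@@H]2O[C@]2(C)CCC=C(C)C)cc1 | intermediate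
12 | (E)-C1 allylic alcohol with C6–OPMB | COc1ccc(COC/C=C(\C)CC[C@@H]2O[C@]2(C)CC/C=C(\C)CO)cc1 | intermediate
13 | (E)-C1 enal with C6–OPMB | COc1ccc(COC/C=C(\C)CC[C@@H]2O[C@]2(C)CC/C=C(\C)C=O)cc1 | intermediate
14 | methyl 2-methylacetoacetate | COC(=O)C(C)C(C)=O | starting material
15 | methyl 2-methyl-3-(trimethylsilyloxy)but-2-enoate | COC(=O)C(C)=C(C)O[Si](C)(C)C | intermediate
16 | lithium dienolate of 15 (not isolated) | COC([O-])=C(C)C(=C)O[Si](C)(C)C.[Li+] | intermediate
17 | 1-methoxy-2-methyl-1,3-bis(trimethylsilyloxy)buta-1,3-diene | COC(O[Si](C)(C)C)=C(C)C(=C)O[Si](C)(C)C | intermediate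
18 | bis-silylated aldol adduct, C1–OTMS and C3 TMS enol ether (not isolated) | COC(=O)C(C)=C(O[Si](C)(C)C)C[C@@H](O[Si](C)(C)C)/C(C)=C/CC[C@@]1(C)O[C@H]1CC/C(C)=C/COCc1ccc(OC)cc1 | intermediate
19 | (1R)-δ-hydroxy β-keto ester, C4 epimers | COC(=O)C(C)C(=O)C[C@@H](O)/C(C)=C/CC[C@@]1(C)O[C@H]1CC/C(C)=C/COCc1ccc(OC)cc1 | intermediate
20 | (1R)-δ-(tert-butyldimethylsilyloxy) β-keto ester, C4 epimers | COC(=O)C(C)C(=O)C[C@@H](O[Si](C)(C)C(C)(C)C)/C(C)=C/CC[C@@]1(C)O[C@H]1CC/C(C)=C/COCc1ccc(OC)cc1 | intermediate
21 | chelated lithium enolate of 20 (not isolated) | COC(=O)/C(C)=C(\[O-])C[C@@H](O[Si](C)(C)C(C)(C)C)/C(C)=C/CC[C@@]1(C)O[C@H]1CC/C(C)=C/COCc1ccc(OC)cc1.[Li+] | intermediate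
22 | (Z)-enol triflate, OTf cis to CO2Me, C6–OPMB | COC(=O)/C(C)=C(OS(=O)(=O)C(F)(F)F)/C[C@@H](O[Si](C)(C)C(C)(C)C)/C(C)=C/CC[C@@]1(C)O[C@H]1CC/C(C)=C/COCc1ccc(OC)cc1 | intermediate
23 | (Z)-enol triflate, C6 allylic alcohol | COC(=O)/C(C)=C(OS(=O)(=O)C(F)(F)F)/C[C@@H](O[Si](C)(C)C(C)(C)C)/C(C)=C/CC[C@@]1(C)O[C@H]1CC/C(C)=C/CO | intermediate
24 | open-chain (Z)-enol triflate C6 enal | COC(=O)/C(C)=C(OS(=O)(=O)C(F)(F)F)/C[C@@H](O[Si](C)(C)C(C)(C)C)/C(C)=C/CC[C@@]1(C)O[C@H]1CC/C(C)=C/C=O | intermediate
25 | ring-closed (6R)-γ-hydroxy (Z)-enoate, present as its Cr(III) alkoxide, drawn as the alcohol (not isolated) | COC(=O)/C(C)=C1/C[C@@H](O[Si](C)(C)C(C)(C)C)/C(C)=C/CC[C@@]2(C)O[C@H]2CC/C(C)=C/[C@H]1O | intermediate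
26 | macrocyclic butenolide, C1 tert-butyldimethylsilyl ether | CC(C)(C)[Si](C)(C)O[C@@H]1CC2=C(C)C(=O)O[C@@H]2/C=C(\C)CC[C@@H]2O[C@]2(C)CC/C=C/1C | intermediate
27 | macrocyclic butenolide, C1 alcohol | O[C@@H]1CC2=C(C)C(=O)O[C@@H]2/C=C(\C)CC[C@@H]2O[C@]2(C)CC/C=C/1C | intermediate
28 | CNP0302675.1 | CC(=O)O[C@@H]1CC2=C(C)C(=O)O[C@@H]2/C=C(\C)CC[C@@H]2O[C@]2(C)CC/C=C/1C | target

Total step count: 19.
Longest linear sequence: 17 (steps 1–9 and 12–19, from nerol); steps 10 and 11 form the side branch.

Steps most likely to fail

1. Step 17 (proposed new method).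
- What may go wrong: protonation or reduction of the hindered, ester-chelated alkenyl metal before it reaches the aldehyde; base-induced loss of triflic acid; oligomerisation; or poor facial selectivity at C6.
- Fallback: known chemistry that separates ring closure from lactone formation and uses an ordinary, more nucleophilic alkenyl triflate. It sets out from 22. DIBAL-H (CH2Cl2, −78 °C) reduces the ester to the (Z)-triflyloxy allylic alcohol F1. TBSCl/imidazole gives the bis-silyl ether F2, buffered DDQ frees the C6 allylic alcohol F3, and MnO2 gives the enal F4. A conventional Nozaki–Hiyama–Kishi macrocyclisation of this unactivated alkenyl triflate (same Cr–ligand system, slow addition) gives the 14-membered bis-allylic alcohol F5, and TBAF/AcOH frees the triol F6. TEMPO/PhI(OAc)2 oxidises only the primary allylic alcohol. The resulting aldehyde is captured by the cis C6 hydroxyl as the lactol F7, which is oxidised further in the same flask to the butenolide. That product is 27, where the route is rejoined before step 19.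

2. Step 12.
- What may go wrong: slow turnover and poor facial selectivity with an α-branched enal and a C4-methylated diene, or opening of the epoxide during the Lewis acid stage or the desilylation.
- Fallback: auxiliary control replaces catalyst control, and C3–C5 are added afterwards. It sets out from 13. The tin(II) enolate of N-acetyl-(4S)-4-isopropyl-1,3-thiazolidine-2-thione (Sn(OTf)2, N-ethylpiperidine, CH2Cl2, −78 °C) adds to the enal in a thiazolidinethione acetate aldol reaction. This gives the (R)-β-hydroxy acyl thiazolidinethione F8, from which the minor diastereomer can be removed by chromatography. The magnesium enolate of potassium methyl 2-methylmalonate (MgCl2, imidazole, THF, rt) then displaces the auxiliary with loss of CO2 (decarboxylative Claisen condensation). The product is 19, where the route is rejoined before step 13.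

3. Step 3.
- What may go wrong: decomposition of the triflate before coupling, competing attack of the dianion on the epoxide, or cyclisation of the product enolate onto the epoxide.
- Fallback: olefination replaces alkylation and the β-keto ester is bypassed. It sets out from 2. Parikh–Doering oxidation gives the epoxy aldehyde F9. Wittig reaction with 1-(triphenylphosphoranylidene)propan-2-one gives the (E)-epoxy enone F10. Diimide (2-nitrobenzenesulfonyl hydrazide, Et3N, CH2Cl2) saturates only the disubstituted olefin to give the epoxy methyl ketone F11. Horner–Wadsworth–Emmons olefination with trimethyl phosphonoacetate/NaH should favour the E enoate, which is separated from its Z isomer by chromatography. That product is 9, where the route is rejoined before step 6.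

Further compounds
F1 | step 17 | (Z)-triflyloxy allylic alcohol (C5H2OH in place of the ester of 22) | OC/C(C)=C(OS(=O)(=O)C(F)(F)F)/C[C@@H](O[Si](C)(C)C(C)(C)C)/C(C)=C/CC[C@@]1(C)O[C@H]1CC/C(C)=C/COCc1ccc(OC)cc1
F2 | step 17 | bis-silyl ether (C1 and C5 OTBS, C6–OPMB) | CC(C)(C)[Si](C)(C)OC/C(C)=C(OS(=O)(=O)C(F)(F)F)/C[C@@H](O[Si](C)(C)C(C)(C)C)/C(C)=C/CC[C@@]1(C)O[C@H]1CC/C(C)=C/COCc1ccc(OC)cc1
F3 | step 17 | C6 allylic alcohol of the bis-silyl ether | CC(C)(C)[Si](C)(C)OC/C(C)=C(OS(=O)(=O)C(F)(F)F)/C[C@@H](O[Si](C)(C)C(C)(C)C)/C(C)=C/CC[C@@]1(C)O[C@H]1CC/C(C)=C/CO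
F4 | step 17 | C6 enal of the bis-silyl ether | CC(C)(C)[Si](C)(C)OC/C(C)=C(OS(=O)(=O)C(F)(F)F)/C[C@@H](O[Si](C)(C)C(C)(C)C)/C(C)=C/CC[C@@]1(C)O[C@H]1CC/C(C)=C/C=O
F5 | step 17 | 14-membered (6R) bis-allylic alcohol with exocyclic C3=C4(Me)CH2OTBS | CC(C)(C)[Si](C)(C)OC/C(C)=C1/C[C@@H](O[Si](C)(C)C(C)(C)C)/C(C)=C/CC[C@@]2(C)O[C@H]2CC/C(C)=C/[C@H]1O
F6 | step 17 | macrocyclic triol (C1, C5, C6 hydroxyls) | OC/C(C)=C1/C[C@@H](O)/C(C)=C/CC[C@@]2(C)O[C@H]2CC/C(C)=C/[C@H]1O
F7 | step 17 | macrocyclic lactol (C5 hemiacetal, anomers) | O[C@@H]1CC2=C(C)C(O)O[C@@H]2/C=C(\C)CC[C@@H]2O[C@]2(C)CC/C=C/1C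
F8 | step 12 | (R)-β-hydroxy acyl (4S)-4-isopropylthiazolidine-2-thione | CC(C)[C@H]1CSC(=S)N1C(=O)C[C@@H](O)/C(C)=C/CC[C@@]2(C)O[C@H]2CC/C(C)=C/COCc2ccc(OC)cc2
F9 | step 3 | (2R,3R)-3-methyl-3-(4-methylpent-3-en-1-yl)oxirane-2-carbaldehyde | O=C[C@@H]1O[C@]1(C)CCC=C(C)C
F10 | step 3 | (3E)-4-[(2S,3R)-3-methyl-3-(4-methylpent-3-en-1-yl)oxiran-2-yl]but-3-en-2-one | CC(=O)/C=C/[C@@H]1O[C@]1(C)CCC=C(C)C
F11 | step 3 | 4-[(2S,3R)-3-methyl-3-(4-methylpent-3-en-1-yl)oxiran-2-yl]butan-2-one | CC(=O)CC[C@@H]1O[C@]1(C)CCC=C(C)C
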